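## Retrosynthetic overview

- 28 ⇐ alkyne 27 (Z-enol acetate by ruthenium-catalysed anti-Markovnikov addition of AcOH) ⇐ diol 24 (8-O-angeloylation, then 9-O-acetylation) ⇐ lactone 21 (α-methylenation).
- C9–OH ⇐ C9 ketone; C8–OH and C7–H ⇐ reductive hydroxylation of enone lactone 17; C11–C12 ⇐ ethyl acetate enolate on a C7 ketone plus oxidative 1,3-transposition; C6–OH ⇐ α′-hydroxylation; C1≡C2 ⇐ C10 formyl group.
- Cyclohexane C5–C10 ⇐ [4+2] of E-dienal 3 (C5, C10 and their substituents) with 1-(acylamino)-3-siloxybutadiene 7 (C6–C9), forming C5–C6 and C9–C10.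
- Feature: in the only carbocycle, quaternary C10 (methyl plus the C1 arm) is next to C5, and the C1 arm is trans to the C5 isopropenyl group. That pair is the E-geometry of an α-methyl dienal, and C7, two atoms on, is where the diene oxygen ends up as a ketone.
- Ring order: cyclohexane (step 5), then the γ-lactone O–C6/C7–C11–C12 (step 11).

Key step: step 5

Numbering used throughout: ring carbons C5–C10 as above; C11, C12, C13 are the lactone α-carbon, carbonyl and exocyclic methylene; C1, C2 are the two-carbon arm on C10. β is the face of the C10 methyl group, α the opposite face. The target is 5β-isopropenyl, 6α-O (lactone), 7α-H, 8α-angeloyloxy, 9β-acetoxy, 10β-methyl, i.e. (5S,6R,7S,8R,9R,10S).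

Assumption: the (S,S)-salen ligand is written for step 5; the diene must reach the C2-Re face of the bound dienal, and the antipodal ligand is used if induction runs the other way.

## Route

Step 1
Reactants: 1 methacrolein; 2 2-(triphenyl-λ5-phosphanylidene)propanal
Product: 3 (2E)-2,4-dimethylpenta-2,4-dienal
Conditions: PhH, 70 °C (sealed), excess 1; distil
Reagents that add atoms: none
Why: Wittig olefination with a formyl-stabilised ylide should give the E-enal under thermodynamic control and avoids the self-condensation and Michael addition that a crossed aldol of propanal with methacrolein would suffer.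

Step 2
Reactants: 4 (3E)-4-(dimethylamino)but-3-en-2-one
Product: 5 (3Z)-4-(benzylamino)but-3-en-2-one
Conditions: BnNH2, EtOH, rt → 50 °C
Reagents that add atoms: benzylamine, NCc1ccccc1
Why: Amine exchange (addition–elimination) on a vinylogous amide, driven by loss of volatile dimethylamine and by the hydrogen-bonded Z secondary enaminone.

Step 3
Reactants: 5 (3Z)-4-(benzylamino)but-3-en-2-one
Product: 6 methyl benzyl[(1E)-3-oxobut-1-en-1-yl]carbamate
Conditions: NaHMDS, THF, −78 °C; ClCO2Me, −78 → 0 °C
Reagents that add atoms: methyl chloroformate, COC(Cl)=O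
Why: N-acylation of the sodium salt of the vinylogous amide should give the vinylogous imide, whose nitrogen lone pair is attenuated by the carbamate.

Step 4
Reactants: 6 methyl benzyl[(1E)-3-oxobut-1-en-1-yl]carbamate
Product: 7 methyl benzyl[(1E)-3-{[tert-butyl(dimethyl)silyl]oxy}buta-1,3-dien-1-yl]carbamate
Conditions: KHMDS, THF, −78 °C; TBSCl, −78 °C → rt
Reagents that add atoms: tert-butyldimethylsilyl chloride, CC(C)(C)[Si](C)(C)Cl
Why: Kinetic deprotonation of the methyl ketone and O-silylation of the cross-conjugated potassium enolate should give the 2-siloxydiene with the E-enamide geometry retained.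

Step 5
Reactants: 3 (2E)-2,4-dimethylpenta-2,4-dienal; 7 methyl benzyl[(1E)-3-{[tert-butyl(dimethyl)silyl]oxy}buta-1,3-dien-1-yl]carbamate
Product: 9 enone aldehyde (1R,6S)-1-methyl-4-oxo-6-(prop-1-en-2-yl)cyclohex-2-ene-1-carbaldehyde, via cycloadduct 8 (not isolated)
Conditions: (S,S)-(salen)CrSbF6 (5 mol%; salen = N,N′-bis(3,5-di-tert-butylsalicylidene)cyclohexane-1,2-diaminate), 4 Å MS, CH2Cl2, −40 → 0 °C; then aq. HF, MeCN, 0 °C
Reagents that add atoms: none
Why: The cationic trivalent chromium centre binds the formyl oxygen of 3 and the siloxydiene adds across the α,β-bond in a concerted, asynchronous [4+2] cycloaddition, its CH2 terminus bonding to C5 (β-carbon) and its nitrogen-bearing terminus to C10 (α-carbon); the closest known reaction type is the (salen)Cr-catalysed Diels–Alder reaction of 1-(acylamino)-3-siloxybutadienes with α-substituted acroleins, which already builds formyl-bearing quaternary carbons. The cyclohexane ring C5–C10 is closed by this intermolecular cycloaddition, both ring bonds (C5–C6 and C9–C10) forming in the one step. C10 is set by the salen ligand, which should leave the C2-Re face of the bound enal open, and C5 follows from C10 because suprafacial addition turns the E-geometry of the enal into the trans relation of formyl and isopropenyl; the endo-derived C9 centre is erased when HF hydrolyses the silyl enol ether and the carbamate leaves by β-elimination. The step needs regioselectivity, fixed by the push of nitrogen and siloxy oxygen onto the diene CH2 terminus, and chemoselectivity for the α,β-alkene over the γ,δ-alkene and the C=O group, which rests on Lewis-acid activation of the conjugated π-bond and the low dienophilicity of the remote isopropenyl unit. The carbamate on nitrogen is what allows catalysis: it slows the uncatalysed racemic reaction and gives a non-basic cycloadduct that does not bind chromium.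

Step 6
Reactants: 9 enone aldehyde (1R,6S)-1-methyl-4-oxo-6-(prop-1-en-2-yl)cyclohex-2-ene-1-carbaldehyde
Product: 10 (4R,5S)-4-ethynyl-4-methyl-5-(prop-1-en-2-yl)cyclohex-2-en-1-one
Conditions: dimethyl (1-diazo-2-oxopropyl)phosphonate, K2CO3, MeOH, 0 °C → rt
Reagents that add atoms: dimethyl (1-diazo-2-oxopropyl)phosphonate, CC(=O)C(=[N+]=[N-])P(=O)(OC)OC
Why: Seyferth–Gilbert homologation in the Ohira–Bestmann form converts the aldehyde, which reacts far faster than the enone carbonyl, into the terminal alkyne; the quaternary α-carbon cannot epimerise and the low temperature limits methoxide attack on the formyl group.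

Step 7
Reactants: 10 (4R,5S)-4-ethynyl-4-methyl-5-(prop-1-en-2-yl)cyclohex-2-en-1-one
Product: 11 (4R,5S,6R)-4-ethynyl-6-hydroxy-4-methyl-5-(prop-1-en-2-yl)cyclohex-2-en-1-one (6α-OH)
Conditions: KHMDS (1.05 equiv), THF, −78 °C; 2-(benzenesulfonyl)-3-phenyloxaziridine, −78 °C; AcOH quench
Reagents that add atoms: 2-(benzenesulfonyl)-3-phenyloxaziridine, O=S(=O)(c1ccccc1)N1OC1c1ccccc1
Why: Davis oxidation of the kinetic α′-enolate (only C6 can be deprotonated, since C10 is quaternary and the ketone C–H is more acidic than the alkyne C–H) should deliver oxygen to the α-face, anti to the 5β-isopropenyl and pseudoaxial 10β-methyl groups, giving the equatorial 6α-alcohol, which is also the more stable epimer.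

Step 8
Reactants: 11 (4R,5S,6R)-4-ethynyl-6-hydroxy-4-methyl-5-(prop-1-en-2-yl)cyclohex-2-en-1-one
Product: 12 (4R,5S,6R)-6-{[tert-butyl(dimethyl)silyl]oxy}-4-ethynyl-4-methyl-5-(prop-1-en-2-yl)cyclohex-2-en-1-one
Conditions: TBSCl, imidazole, DMF, rt
Reagents that add atoms: tert-butyldimethylsilyl chloride, CC(C)(C)[Si](C)(C)Cl
Why: Standard silylation of the secondary α-hydroxy ketone protects O6 against the enolate addition and the chromium oxidation that follow.

Step 9
Reactants: 12 (4R,5S,6R)-6-{[tert-butyl(dimethyl)silyl]oxy}-4-ethynyl-4-methyl-5-(prop-1-en-2-yl)cyclohex-2-en-1-one; 13 ethyl acetate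
Product: 14 tertiary allylic alcohol: C7(OH)(CH2CO2Et), C8=C9, 6α-OTBS, 10α-ethynyl, 10β-methyl, 5β-isopropenyl
Conditions: LDA, 13 (3 equiv), THF, −78 °C; then 12, −78 °C; AcOH quench at −78 °C
Reagents that add atoms: none
Why: Aldol-type 1,2-addition of the lithium ester enolate to the enone carbonyl is favoured at low temperature and by the neopentyl character of the conjugate position C9; the C7 configuration (7α-OH drawn, from attack anti to the silyloxy group) is lost in the next step.

Step 10
Reactants: 14 tertiary allylic alcohol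
Product: 15 γ-silyloxy enone ester: C9=O, C7=C8, C7–CH2CO2Et, 6α-OTBS, 10α-ethynyl, 10β-methyl, 5β-isopropenyl
Conditions: pyridinium chlorochromate, (C5H5NH)[CrO3Cl], 4 Å MS, CH2Cl2, rt
Reagents that add atoms: pyridinium chlorochromate, [O-][Cr](=O)(=O)Cl.c1cc[nH+]cc1 (supplies the C9 oxygen; the C7 oxygen leaves on chromium)
Why: Dauben–Babler oxidative 1,3-transposition: the chromate ester of the tertiary allylic alcohol undergoes a [3,3]-shift to C9 and is oxidised there, which moves the carbonyl to C9 and leaves the acetate chain on sp2 C7.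

Step 11
Reactants: 15 γ-silyloxy enone ester
Product: 17 enone lactone: 6α,12-olide fused at C6–C7 with C7=C8–C9=O, 10α-ethynyl, 10β-methyl, 5β-isopropenyl, via hydroxy ester 16 (not isolated)
Conditions: HF·pyridine, THF, 0 °C → rt; then CSA (cat.), CH2Cl2, rt
Reagents that add atoms: none
Why: Fluoride desilylation frees the 6α-hydroxyl, which lies beside the in-plane ester chain and should close the γ-lactone by acid-catalysed 5-exo-trig transesterification without touching C6 or the isopropenyl group.

Step 12
Reactants: 17 enone lactone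
Product: 19 8α-hydroxy-9-oxo-6α,12-olide (trans-fused lactone, 7α-H), via 8α-hydroperoxide 18 (not isolated)
Conditions: Mn(dpm)3 (5 mol%), PhSiH3 (1.3 equiv), O2 (1 atm), i-PrOH/CH2Cl2, 0 °C; then P(OEt)3
Reagents that add atoms: dioxygen, O=O
Why: Manganese-hydride hydrogen-atom transfer to the enone (Mukaiyama-type reductive α-hydroxylation) puts H on C7 and, after O2 capture of the C8 radical and phosphite reduction, OH on C8: the planar lactone holds O6 in the enone plane, so H should arrive axially on the α-face (chair-like, anti to the 5β-isopropenyl group) to give the trans-fused lactone, O2 should add to C8 anti to the axial 10β-methyl group to give the equatorial 8α-oxygen, and the conjugated enone is expected to react before the isolated isopropenyl alkene.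

Step 13
Reactants: 19 8α-hydroxy-9-oxo-6α,12-olide
Product: 20 8α,9β-dihydroxy-6α,12-olide
Conditions: NaBH4, CeCl3·7H2O, MeOH, −78 → −40 °C
Reagents that add atoms: none
Why: Luche-type reduction with a small hydride should attack C9 axially from the α-face, away from the axial 10β-methyl group, to give the equatorial 9β-alcohol, while the cold, weakly basic medium spares the lactone.

Step 14
Reactants: 20 8α,9β-dihydroxy-6α,12-olide
Product: 21 8α,9β-O-isopropylidene-6α,12-olide
Conditions: 2-methoxypropene, PPTS (cat.), CH2Cl2, 0 °C → rt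
Reagents that add atoms: 2-methoxypropene, COC(C)=C
Why: Kinetic transacetalisation ties the trans-diequatorial diol into a dioxolane, which is inert to the basic methylenation and blocks O8 from attacking the lactone.

Step 15
Reactants: 21 8α,9β-O-isopropylidene-6α,12-olide
Product: 23 8α,9β-O-isopropylidene-11(13)-methylene-6α,12-olide, via sodium hydroxymethylene-lactone salt 22 (not isolated)
Conditions: NaH, HCO2Et, Et2O (cat. EtOH), rt; then (CH2O)n, THF, 65 °C
Reagents that add atoms: formaldehyde (as paraformaldehyde), C=O; ethyl formate, CCOC=O (its formyl carbon stays only in 22)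
Why: Claisen formylation at C11 followed by aldol addition to formaldehyde, formyl transfer and loss of formate is an established α-methylenation of γ-lactones that needs no amide base, so the terminal alkyne C–H is left alone.

Step 16
Reactants: 23 8α,9β-O-isopropylidene-11(13)-methylene-6α,12-olide
Product: 24 8α,9β-dihydroxy-11(13)-methylene-6α,12-olide
Conditions: AcOH/H2O 4:1, 40 °C
Reagents that add atoms: none
Why: The strained trans-fused dioxolane should hydrolyse under mild acid, which the α-methylene lactone, alkyne and isopropenyl group tolerate and which is too weak to move the lactone to O8.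

Step 17
Reactants: 24 8α,9β-dihydroxy-11(13)-methylene-6α,12-olide; 25 angelic acid
Product: 26 8α-angeloyloxy-9β-hydroxy-11(13)-methylene-6α,12-olide
Conditions: 25, 2,4,6-trichlorobenzoyl chloride, Et3N, PhMe, rt; then 24, 75 °C
Reagents that add atoms: none
Why: Yamaguchi-type mixed-anhydride esterification without a nucleophilic catalyst keeps the Z-geometry of the angelate, and the bulky acyl donor should take the C8 hydroxyl because the C9 hydroxyl is neopentyl, next to quaternary C10.

Step 18
Reactants: 26 8α-angeloyloxy-9β-hydroxy-11(13)-methylene-6α,12-olide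
Product: 27 9β-acetoxy-8α-angeloyloxy-10α-ethynyl-11(13)-methylene-6α,12-olide
Conditions: Ac2O, DMAP, pyridine, CH2Cl2, rt
Reagents that add atoms: acetic anhydride, CC(=O)OC(C)=O
Why: DMAP-catalysed acylation with the small acetyl donor should esterify the remaining hindered 9β-alcohol.

Step 19
Reactants: 27 9β-acetoxy-8α-angeloyloxy-10α-ethynyl-11(13)-methylene-6α,12-olide
Product: 28 target CNP0582479.1
Conditions: Ru(2-methylallyl)2(dppb) (5 mol%; dppb = 1,4-bis(diphenylphosphino)butane), AcOH, PhMe, 60 °C
Reagents that add atoms: acetic acid, CC(=O)O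
Why: Anti-Markovnikov trans-addition of a carboxylic acid to a terminal alkyne through a divalent ruthenium vinylidene, in which acetate attacks the metal-bound carbon and protonolysis releases the (Z)-enol ester; the bulky quaternary substituent reinforces attack at the terminal carbon.

## Compound list

1 | methacrolein (2-methylprop-2-enal) | CC(=C)C=O | starting material
2 | 2-(triphenyl-λ5-phosphanylidene)propanal | CC(C=O)=P(c1ccccc1)(c1ccccc1)c1ccccc1 | starting material
3 | (2E)-2,4-dimethylpenta-2,4-dienal | O=C/C(C)=C/C(C)=C | intermediate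
4 | (3E)-4-(dimethylamino)but-3-en-2-one | CN(C)/C=C/C(C)=O | starting material
5 | (3Z)-4-(benzylamino)but-3-en-2-one | CC(=O)/C=C\NCc1ccccc1 | intermediate
6 | methyl benzyl[(1E)-3-oxobut-1-en-1-yl]carbamate | COC(=O)N(Cc1ccccc1)/C=C/C(C)=O | intermediate
7 | methyl benzyl[(1E)-3-{[tert-butyl(dimethyl)silyl]oxy}buta-1,3-dien-1-yl]carbamate | COC(=O)N(Cc1ccccc1)/C=C/C(=C)O[Si](C)(C)C(C)(C)C | intermediate (key-step precursor)
8 | cycloadduct: C7 silyl enol ether, C9 N(Bn)CO2Me cis to the C10 formyl group, formyl trans to 5-isopropenyl | CC(C)(C)[Si](C)(C)OC1=C[C@@H](N(Cc2ccccc2)C(=O)OC)[C@@](C)(C=O)[C@@H](C1)C(=C)C | intermediate (not isolated)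
9 | (1R,6S)-1-methyl-4-oxo-6-(prop-1-en-2-yl)cyclohex-2-ene-1-carbaldehyde | O=C1C=C[C@@](C)(C=O)[C@@H](C1)C(=C)C | intermediate (key-step product)
10 | (4R,5S)-4-ethynyl-4-methyl-5-(prop-1-en-2-yl)cyclohex-2-en-1-one | O=C1C=C[C@@](C)(C#C)[C@@H](C1)C(=C)C | intermediate
11 | (4R,5S,6R)-4-ethynyl-6-hydroxy-4-methyl-5-(prop-1-en-2-yl)cyclohex-2-en-1-one | O[C@H]2C(=O)C=C[C@@](C)(C#C)[C@@H]2C(=C)C | intermediate
12 | (4R,5S,6R)-6-{[tert-butyl(dimethyl)silyl]oxy}-4-ethynyl-4-methyl-5-(prop-1-en-2-yl)cyclohex-2-en-1-one | CC(C)(C)[Si](C)(C)O[C@H]2C(=O)C=C[C@@](C)(C#C)[C@@H]2C(=C)C | intermediate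
13 | ethyl acetate | CCOC(C)=O | starting material
14 | tertiary allylic alcohol, C7(OH)(CH2CO2Et), C8=C9, 6α-OTBS (7α-OH epimer drawn; both epimers converge) | CC(C)(C)[Si](C)(C)O[C@H]2[C@](O)(CC(=O)OCC)C=C[C@@](C)(C#C)[C@@H]2C(=C)C | intermediate
15 | γ-silyloxy enone ester, C9=O, C7=C8, C7–CH2CO2Et, 6α-OTBS | CC(C)(C)[Si](C)(C)O[C@H]2C(CC(=O)OCC)=CC(=O)[C@@](C)(C#C)[C@@H]2C(=C)C | intermediate
16 | 6α-hydroxy enone ester | O[C@H]2C(CC(=O)OCC)=CC(=O)[C@@](C)(C#C)[C@@H]2C(=C)C | intermediate (not isolated)
17 | enone lactone, 6α,12-olide with C7=C8–C9=O | C1C(=O)O[C@H]2C1=CC(=O)[C@@](C)(C#C)[C@@H]2C(=C)C | intermediate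
18 | 8α-hydroperoxy-9-oxo-6α,12-olide (7α-H) | C1C(=O)O[C@H]2[C@H]1[C@@H](OO)C(=O)[C@@](C)(C#C)[C@@H]2C(=C)C | intermediate (not isolated)
19 | 8α-hydroxy-9-oxo-6α,12-olide (trans-fused, 7α-H) | C1C(=O)O[C@H]2[C@H]1[C@@H](O)C(=O)[C@@](C)(C#C)[C@@H]2C(=C)C | intermediate
20 | 8α,9β-dihydroxy-6α,12-olide | C1C(=O)O[C@H]2[C@H]1[C@@H](O)[C@H](O)[C@@](C)(C#C)[C@@H]2C(=C)C | intermediate
21 | 8α,9β-O-isopropylidene-6α,12-olide | C1C(=O)O[C@H]2[C@H]1[C@@H](OC(C)(C)O3)[C@H]3[C@@](C)(C#C)[C@@H]2C(=C)C | intermediate
22 | sodium salt of the 11-(hydroxymethylene) lactone | [Na+].[O-]C=C1C(=O)O[C@H]2[C@H]1[C@@H](OC(C)(C)O3)[C@H]3[C@@](C)(C#C)[C@@H]2C(=C)C | intermediate (not isolated)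
23 | 8α,9β-O-isopropylidene-11(13)-methylene-6α,12-olide | C=C1C(=O)O[C@H]2[C@H]1[C@@H](OC(C)(C)O3)[C@H]3[C@@](C)(C#C)[C@@H]2C(=C)C | intermediate
24 | 8α,9β-dihydroxy-11(13)-methylene-6α,12-olide | C=C1C(=O)O[C@H]2[C@H]1[C@@H](O)[C@H](O)[C@@](C)(C#C)[C@@H]2C(=C)C | intermediate
25 | angelic acid, (2Z)-2-methylbut-2-enoic acid | C/C=C(/C)C(=O)O | starting material
26 | 8α-angeloyloxy-9β-hydroxy-11(13)-methylene-6α,12-olide | C=C1C(=O)O[C@H]2[C@H]1[C@@H](OC(=O)/C(C)=C\C)[C@H](O)[C@@](C)(C#C)[C@@H]2C(=C)C | intermediate
27 | 9β-acetoxy-8α-angeloyloxy-10α-ethynyl-11(13)-methylene-6α,12-olide | C=C1C(=O)O[C@H]2[C@H]1[C@@H](OC(=O)/C(C)=C\C)[C@H](OC(C)=O)[C@@](C)(C#C)[C@@H]2C(=C)C | intermediate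
28 | CNP0582479.1: (5S,6R,7S,8R,9R,10S) 9β-acetoxy-10α-[(Z)-2-acetoxyvinyl]-8α-angeloyloxy-5β-isopropenyl-10β-methyl-11(13)-methylene-6α,12-olide | C=C1C(=O)O[C@H]2[C@H]1[C@@H](OC(=O)/C(C)=C\C)[C@H](OC(C)=O)[C@@](C)(/C=C\OC(C)=O)[C@@H]2C(=C)C | target

## Step count

Total steps: 19. Longest linear sequence: 18 steps (4 → 28, steps 2–19).

## Steps most likely to fail

1. Step 5. The trisubstituted dienal may be too sluggish a dienophile for the carbamate-attenuated diene. Cycloaddition at the α,β-bond could then lose out to hetero-cycloaddition at the chromium-bound C=O or to diene decomposition, or proceed with poor facial selectivity.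
Fallback (auxiliary control with a more nucleophilic diene and no Lewis acid), setting out from 4 and 3 and returning at 9: amine exchange of 4 with (2R,5R)-2,5-diphenylpyrrolidine should give (3E)-4-[(2R,5R)-2,5-diphenylpyrrolidin-1-yl]but-3-en-2-one F1. KHMDS/TBSCl should convert it into the C2-symmetric diene (2R,5R)-1-[(1E)-3-{[tert-butyl(dimethyl)silyl]oxy}buta-1,3-dien-1-yl]-2,5-diphenylpyrrolidine F2. Thermal [4+2] reaction with 3 (PhMe, rt → 60 °C) should give the auxiliary cycloadduct F3, and aq. HF in MeCN should hydrolyse it and eliminate the amine to give 9, with the pyrrolidine recovered. The antipodal auxiliary is used if the facial sense requires it.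

2. Step 12. Hydrogen may be delivered to the β-face of C7, giving the cis-fused lactone, or the manganese hydride may hydrate the isopropenyl alkene in competition with the enone.

3. Step 6. During the slow homologation of the neopentyl aldehyde, methoxide may remove the formyl group through the extended enolate of the enone (vinylogous retro-Claisen cleavage) or add to the enone.
Fallback (homologation before the enone is unmasked), setting out from 8 and returning at 10: the crude cycloadduct 8, with the acid treatment of step 5 left out, is treated with lithiated trimethylsilyldiazomethane (TMSCHN2, n-BuLi, THF, −78 → 0 °C; Colvin rearrangement). This should give the alkynyl cycloadduct F4, which has no enone and so no path for deformylation. Aq. HF in MeCN should then hydrolyse the silyl enol ether and eliminate the carbamate to give 10.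

## Further compounds

F1 | step 5 | (3E)-4-[(2R,5R)-2,5-diphenylpyrrolidin-1-yl]but-3-en-2-one | CC(=O)/C=C/N1[C@@H](c2ccccc2)CC[C@@H]1c1ccccc1
F2 | step 5 | (2R,5R)-1-[(1E)-3-{[tert-butyl(dimethyl)silyl]oxy}buta-1,3-dien-1-yl]-2,5-diphenylpyrrolidine | C=C(O[Si](C)(C)C(C)(C)C)/C=C/N1[C@@H](c2ccccc2)CC[C@@H]1c1ccccc1
F3 | step 5 | auxiliary cycloadduct, C7 silyl enol ether, C9 pyrrolidinyl cis to the C10 formyl group | CC(C)(C)[Si](C)(C)OC1=C[C@@H](N2[C@@H](c3ccccc3)CC[C@@H]2c2ccccc2)[C@@](C)(C=O)[C@@H](C1)C(=C)C
F4 | step 6 | alkynyl cycloadduct, C7 silyl enol ether, C9 N(Bn)CO2Me, 10α-ethynyl | CC(C)(C)[Si](C)(C)OC1=C[C@@H](N(Cc2ccccc2)C(=O)OC)[C@@](C)(C#C)[C@@H](C1)C(=C)C
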